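## Retrosynthetic overview

1. Target 18 comes from 17 by removing the two O-benzyl groups. The C4–OH of the oxolane comes from the C4–CHO of 15 by Baeyer–Villiger oxidation with retention.
2. 15 comes from a Prins–pinacol union of the (S,E)-diol 12 with aldehyde 13. C2–O1 and C2–C3 form first (oxane cation). The ring methylene C5 then shifts from the carbinol carbon to C4, which makes the C4–C5 bond and closes the oxolane.
3. Enabling feature: in the oxolane ring the fully substituted C4 stands next to the ring methylene C5 on O1, C2 is an aldehyde-derived ArCH–O carbon, and the oxygen on C4 can stand for a formyl group. C4, the expelled formyl carbon and C5 are C1, C2 and C3 of D-glyceraldehyde, whose middle carbon is squeezed out.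
4. 12 comes from Negishi benzylation of the (Z)-iodoalkenol 6, which fixes the E alkene. 6 comes from directed hydroalumination–iodination of alkynol 4, and 4 comes from 1.
5. Ring order: dioxolane acetal 14 (temporary), oxane cation (transient), oxolane (final).

Key step: step 8

Remark on locants: O1, C2 (aryl), C3 (CH2OAc), C4 (OH and benzyl) and C5 (ring CH2) of the oxolane are used for all compounds.

Assumption: in step 8 the tin-bound carbinol oxygen is taken to sit pseudoaxial in the chair, because of A(1,2) strain with the benzyl group. This links (R)-1 to the (2S,3R,4S) series. Compounds 1, 7 and 13 are taken as commercial.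

## Route

Step 1
Reactants: 1 (R)-2,2-dimethyl-1,3-dioxolane-4-carbaldehyde
Product: 2 (S)-4-ethynyl-2,2-dimethyl-1,3-dioxolane
Conditions: dimethyl (1-diazo-2-oxopropyl)phosphonate, K2CO3, MeOH, 0 °C to rt
Reagents that add atoms: dimethyl (1-diazo-2-oxopropyl)phosphonate, CC(=O)C(=[N+]=[N-])P(=O)(OC)OC
Why: Seyferth–Gilbert homologation with the Ohira–Bestmann reagent turns the aldehyde into the terminal alkyne under carbonate conditions mild enough to keep the α-alkoxy stereocentre intact (the descriptor changes from R to S only through the priority rules).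

Step 2
Reactants: 2 (S)-4-ethynyl-2,2-dimethyl-1,3-dioxolane
Product: 4 3-[(4S)-2,2-dimethyl-1,3-dioxolan-4-yl]prop-2-yn-1-ol, via lithium acetylide 3 (not isolated)
Conditions: n-BuLi, THF, −78 °C; (CH2O)n, −78 °C to rt; H2O
Reagents that add atoms: formaldehyde (as paraformaldehyde), C=O
Why: Deprotonation of the terminal alkyne and 1,2-addition of the lithium acetylide to formaldehyde is a standard hydroxymethylation that touches neither the acetonide nor the stereocentre.

Step 3
Reactants: 4 3-[(4S)-2,2-dimethyl-1,3-dioxolan-4-yl]prop-2-yn-1-ol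
Product: 6 (Z)-3-[(4R)-2,2-dimethyl-1,3-dioxolan-4-yl]-3-iodoprop-2-en-1-ol, via cyclic alkenylalanate 5 (not isolated)
Conditions: NaAlH2(OCH2CH2OMe)2, THF, 0 °C to rt; EtOAc; I2, THF, −78 °C; aqueous work-up
Reagents that add atoms: iodine, II
Why: Alkoxide-directed trans-hydroalumination of the propargylic alcohol places aluminium on the distal alkyne carbon in a five-membered alanate, and iodinolysis with retention should give the Z iodoalkene with iodine cis to CH2OH, while the low temperature holds back β-alkoxide elimination to an allene.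

Step 4
Reactants: 7 4-(benzyloxy)-3-methoxybenzyl alcohol
Product: 8 4-(benzyloxy)-3-methoxybenzyl chloride
Conditions: SOCl2, CH2Cl2, 0 °C
Reagents that add atoms: thionyl chloride, ClS(Cl)=O
Why: Chlorodehydroxylation of an electron-rich benzylic alcohol through its chlorosulfite is fast at 0 °C and leaves both aryl ethers alone.

Step 5
Reactants: 6 (Z)-3-[(4R)-2,2-dimethyl-1,3-dioxolan-4-yl]-3-iodoprop-2-en-1-ol; 8 4-(benzyloxy)-3-methoxybenzyl chloride
Product: 10 (E)-4-[4-(benzyloxy)-3-methoxyphenyl]-3-[(4S)-2,2-dimethyl-1,3-dioxolan-4-yl]but-2-en-1-ol, via benzylzinc chloride 9 (not isolated)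
Conditions: 8, Zn dust, LiCl, THF, rt; then 6, Pd(OAc)2 (cat.), SPhos (cat.), THF, rt
Reagents that add atoms: none
Why: Zinc insertion assisted by LiCl gives the benzylic zinc reagent, and Negishi cross-coupling proceeds with retention of alkene geometry, so the benzyl group ends cis to CH2OH (E alkene) with a catalyst system that tolerates the free hydroxyl group.

Step 6
Reactants: 10 (E)-4-[4-(benzyloxy)-3-methoxyphenyl]-3-[(4S)-2,2-dimethyl-1,3-dioxolan-4-yl]but-2-en-1-ol
Product: 11 (E)-4-[4-(benzyloxy)-3-methoxyphenyl]-3-[(4S)-2,2-dimethyl-1,3-dioxolan-4-yl]but-2-enyl acetate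
Conditions: Ac2O, pyridine, DMAP (cat.), CH2Cl2, 0 °C
Reagents that add atoms: acetic anhydride, CC(=O)OC(C)=O
Why: Simple O-acetylation of the only free (primary allylic) hydroxyl group installs the acetate of the target at its final position before any other hydroxyl group exists.

Step 7
Reactants: 11 (E)-4-[4-(benzyloxy)-3-methoxyphenyl]-3-[(4S)-2,2-dimethyl-1,3-dioxolan-4-yl]but-2-enyl acetate
Product: 12 (2E,4S)-3-[4-(benzyloxy)-3-methoxybenzyl]-4,5-dihydroxypent-2-enyl acetate
Conditions: AcOH–H2O 4:1, 40 °C
Reagents that add atoms: none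
Why: Mild acid hydrolysis of the acetonide frees the 1,2-diol without cleaving the acetate, which lies trans to the diol across the alkene and so cannot migrate.

Step 8
Reactants: 12 (2E,4S)-3-[4-(benzyloxy)-3-methoxybenzyl]-4,5-dihydroxypent-2-enyl acetate; 13 4-(benzyloxy)-3-methoxybenzaldehyde
Product: 15 [(2S,3R,4S)-2-[4-(benzyloxy)-3-methoxyphenyl]-4-[4-(benzyloxy)-3-methoxybenzyl]-4-formyloxolan-3-yl]methyl acetate, via dioxolane acetal 14 (not isolated)
Conditions: p-TsOH·H2O (cat.), MgSO4, CH2Cl2, −20 °C; then SnCl4 (0.2 equiv), −20 to 0 °C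
Reagents that add atoms: none
Why: Reversible acetalisation closes the temporary dioxolane 14, SnCl4 opens it at the allylic C–O bond to the (E)-oxocarbenium ion on the primary oxygen, the alkene attacks through its CH terminus (6-endo-trig, chair) to close an oxane and leave a tertiary cation at the benzyl-bearing carbon, and the ring CH2 next to oxygen then shifts from the tin-bound carbinol carbon to this cation (pinacol 1,2-shift, ring contraction), which makes the C4–C5 bond, closes the oxolane and expels the carbinol carbon as the formyl group. The closest known reaction type is the Prins–pinacol synthesis of 3-acyl- and 3-formyloxolanes from alk-3-ene-1,2-diols and aldehydes, including primary/secondary diols that end as a formyl group on a quaternary carbon. C2 is set by the equatorial aryl group of the (E)-oxocarbenium ion, C3 by the E alkene geometry that places CH2OAc equatorial and hence trans to the aryl group, and C4 by the geometry of the contraction, in which the extruded carbinol carbon ends on the face of the aryl group and the benzyl group ends cis to CH2OAc. The absolute sense comes from the single (S)-carbinol centre of 12, whose C–O bond sits pseudoaxial to avoid A(1,2) strain with the benzyl group so that one chair is populated, and this centre is destroyed once it has done its work. The step needs the shift of the ring CH2 to win over hydride shift from the carbinol carbon or from the benzylic CH2, proton loss and acetate participation; the pseudoequatorial carbinol hydrogen is misaligned with the empty orbital, and the alkoxide-assisted shift is intramolecular, strongly downhill and probably merged with the Prins attack at low temperature.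

Step 9
Reactants: 15 [(2S,3R,4S)-2-[4-(benzyloxy)-3-methoxyphenyl]-4-[4-(benzyloxy)-3-methoxybenzyl]-4-formyloxolan-3-yl]methyl acetate
Product: 17 [(2S,3R,4S)-2-[4-(benzyloxy)-3-methoxyphenyl]-4-[4-(benzyloxy)-3-methoxybenzyl]-4-hydroxyoxolan-3-yl]methyl acetate, via formate ester 16 (not isolated)
Conditions: mCPBA, CH2Cl2, 0 °C to rt; aqueous wash, concentrate; then KHCO3 (cat.), MeOH, 0 °C
Reagents that add atoms: 3-chloroperoxybenzoic acid, OOC(=O)c1cccc(Cl)c1
Why: In the Baeyer–Villiger oxidation of this α-quaternary aldehyde the fully substituted C4 should migrate in preference to hydrogen and with retention, so oxygen replaces the formyl group on the same face, and catalytic methanolysis then removes the formate, which is cleaved far faster than the primary acetate.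

Step 10
Reactants: 17 [(2S,3R,4S)-2-[4-(benzyloxy)-3-methoxyphenyl]-4-[4-(benzyloxy)-3-methoxybenzyl]-4-hydroxyoxolan-3-yl]methyl acetate
Product: 18 olivil monoacetate, [(2S,3R,4S)-4-hydroxy-2-(4-hydroxy-3-methoxyphenyl)-4-(4-hydroxy-3-methoxybenzyl)oxolan-3-yl]methyl acetate
Conditions: H2 (1 atm), Pd/C (10 wt %), EtOAc–EtOH, rt, stopped at full debenzylation
Reagents that add atoms: none
Why: Hydrogenolysis of the two aryl benzyl ethers at 1 atm is faster than cleavage of the cyclic benzylic C2–O1 bond and leaves the acetate, the tertiary alcohol and all three stereocentres untouched.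

## Compound list

1 | (R)-2,2-dimethyl-1,3-dioxolane-4-carbaldehyde | O=C[C@H]1COC(C)(C)O1 | starting material
2 | (S)-4-ethynyl-2,2-dimethyl-1,3-dioxolane | C#C[C@H]1COC(C)(C)O1 | intermediate
3 | lithium acetylide of 2 | [Li]C#C[C@H]1COC(C)(C)O1 | intermediate
4 | 3-[(4S)-2,2-dimethyl-1,3-dioxolan-4-yl]prop-2-yn-1-ol | OCC#C[C@H]1COC(C)(C)O1 | intermediate
5 | sodium cyclic alkenylalanate (five-membered O–Al–C=C–C ring, two 2-methoxyethoxy groups on Al) | COCCO[Al-]1(OCCOC)OCC=C1[C@H]1COC(C)(C)O1.[Na+] | intermediate
6 | (Z)-3-[(4R)-2,2-dimethyl-1,3-dioxolan-4-yl]-3-iodoprop-2-en-1-ol | OC/C=C(\I)[C@H]1COC(C)(C)O1 | intermediate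
7 | 4-(benzyloxy)-3-methoxybenzyl alcohol | OCc1ccc(OCc2ccccc2)c(OC)c1 | starting material
8 | 4-(benzyloxy)-3-methoxybenzyl chloride | ClCc1ccc(OCc2ccccc2)c(OC)c1 | intermediate
9 | 4-(benzyloxy)-3-methoxybenzylzinc chloride | Cl[Zn]Cc1ccc(OCc2ccccc2)c(OC)c1 | intermediate
10 | (E)-4-[4-(benzyloxy)-3-methoxyphenyl]-3-[(4S)-2,2-dimethyl-1,3-dioxolan-4-yl]but-2-en-1-ol | OC/C=C(\Cc1ccc(OCc2ccccc2)c(OC)c1)[C@H]1COC(C)(C)O1 | intermediate
11 | (E)-4-[4-(benzyloxy)-3-methoxyphenyl]-3-[(4S)-2,2-dimethyl-1,3-dioxolan-4-yl]but-2-enyl acetate | CC(=O)OC/C=C(\Cc1ccc(OCc2ccccc2)c(OC)c1)[C@H]1COC(C)(C)O1 | intermediate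
12 | (2E,4S)-3-[4-(benzyloxy)-3-methoxybenzyl]-4,5-dihydroxypent-2-enyl acetate | CC(=O)OC/C=C(\Cc1ccc(OCc2ccccc2)c(OC)c1)[C@H](O)CO | intermediate
13 | 4-(benzyloxy)-3-methoxybenzaldehyde | O=Cc1ccc(OCc2ccccc2)c(OC)c1 | starting material
14 | 2-aryl-1,3-dioxolane acetal of 12 with 13 (4S, both epimers at the acetal carbon) | CC(=O)OC/C=C(\Cc1ccc(OCc2ccccc2)c(OC)c1)[C@H]1COC(O1)c1ccc(OCc2ccccc2)c(OC)c1 | intermediate
15 | [(2S,3R,4S)-2-[4-(benzyloxy)-3-methoxyphenyl]-4-[4-(benzyloxy)-3-methoxybenzyl]-4-formyloxolan-3-yl]methyl acetate | COc1cc(C[C@@]2(C=O)CO[C@H](c3ccc(OCc4ccccc4)c(OC)c3)[C@H]2COC(C)=O)ccc1OCc1ccccc1 | intermediate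
16 | [(2S,3R,4S)-2-[4-(benzyloxy)-3-methoxyphenyl]-4-[4-(benzyloxy)-3-methoxybenzyl]-4-(formyloxy)oxolan-3-yl]methyl acetate | COc1cc(C[C@@]2(OC=O)CO[C@H](c3ccc(OCc4ccccc4)c(OC)c3)[C@H]2COC(C)=O)ccc1OCc1ccccc1 | intermediate
17 | [(2S,3R,4S)-2-[4-(benzyloxy)-3-methoxyphenyl]-4-[4-(benzyloxy)-3-methoxybenzyl]-4-hydroxyoxolan-3-yl]methyl acetate | COc1cc(C[C@@]2(O)CO[C@H](c3ccc(OCc4ccccc4)c(OC)c3)[C@H]2COC(C)=O)ccc1OCc1ccccc1 | intermediate
18 | olivil monoacetate | COc1cc(C[C@@]2(O)CO[C@H](c3ccc(O)c(OC)c3)[C@H]2COC(C)=O)ccc1O | target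

## Step count and risks

Total step count: 10.
Longest linear sequence: 9 steps (steps 1, 2, 3, 5, 6, 7, 8, 9 and 10, from 1 to 18).

**Step 8**
- What may go wrong:
  - ionisation or neighbouring-group participation of the allylic acetate under SnCl4;
  - slow attack of the acetate-deactivated alkene on the strongly stabilised oxocarbenium ion;
  - hydride shift from the benzylic CH2 to the tertiary cation;
  - acid-induced Friedel–Crafts closure of the benzyl ring onto C2;
  - incomplete chirality transfer from the carbinol centre.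
- Fallback: the acetate is brought in only after the cationic step, and a more electron-rich, non-participating alkene is used. The fallback sets out from 10.
  - Silylation (t-BuPh2SiCl, imidazole) should give the silyl ether acetonide F1.
  - Hydrolysis (AcOH–H2O) should give the silyl ether diol F2.
  - Acetalisation with 13 should give the silyl ether acetal F3, and its SnCl4-induced Prins–pinacol rearrangement should give the silyl ether formyl oxolane F4.
  - Baeyer–Villiger oxidation should give the silyl ether formate F5, and methanolysis should give the silyl ether tertiary alcohol F6.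
  - Bu4NF buffered with AcOH should give the primary/tertiary diol F7.
  - Ac2O in pyridine acetylates only the primary hydroxyl group, and the fallback comes back to the route at 17.

**Step 9**
- What may go wrong:
  - migration of hydrogen instead of the β-oxygenated quaternary carbon in the Criegee adduct (over-oxidation to the acid);
  - slow peracid addition to the hindered aldehyde, with competing attack on the electron-rich arenes;
  - partial loss of the acetate during formate removal.
- Fallback: radical decarboxylative oxygenation replaces the peracid rearrangement. The fallback sets out from 15.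
  - Pinnick oxidation (NaClO2, NaH2PO4, 2-methylbut-2-ene) should give the carboxylic acid F8.
  - Coupling with 1-hydroxypyridine-2(1H)-thione (DCC) should give the thiohydroxamate ester F9.
  - Visible-light photolysis under O2 with t-BuSH should give the tertiary hydroperoxide F10. Oxygen is taken up on the ring face opposite to the neighbouring CH2OAc group.
  - P(OMe)3 reduces the hydroperoxide, and the fallback comes back to the route at 17.

**Step 5**
- What may go wrong:
  - homocoupling of the electron-rich benzylic zinc reagent while it forms;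
  - its protonation by the free hydroxyl group;
  - slow coupling at the branched iodoalkene.
- Fallback: the polarity of the coupling is reversed. The fallback sets out from 6.
  - Miyaura borylation (B2pin2, PdCl2(dppf), KOAc, dioxane) should give the pinacol alkenylboronate F11 with retained geometry.
  - Suzuki–Miyaura coupling with benzyl chloride 8 as the electrophile (PdCl2(dppf), K2CO3, THF–H2O) comes back to the route at 10.

Further compounds
F1 | step 8 | tert-butyldiphenylsilyl ether of 10 | CC(C)(C)[Si](OC/C=C(\Cc1ccc(OCc2ccccc2)c(OC)c1)[C@H]1COC(C)(C)O1)(c1ccccc1)c1ccccc1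
F2 | step 8 | (2S,3E)-3-[4-(benzyloxy)-3-methoxybenzyl]-5-(tert-butyldiphenylsilyloxy)pent-3-ene-1,2-diol | CC(C)(C)[Si](OC/C=C(\Cc1ccc(OCc2ccccc2)c(OC)c1)[C@H](O)CO)(c1ccccc1)c1ccccc1
F3 | step 8 | 2-aryl-1,3-dioxolane acetal of F2 with 13 | CC(C)(C)[Si](OC/C=C(\Cc1ccc(OCc2ccccc2)c(OC)c1)[C@H]1COC(O1)c1ccc(OCc2ccccc2)c(OC)c1)(c1ccccc1)c1ccccc1
F4 | step 8 | 4-formyl oxolane with CH2OSi(t-Bu)Ph2 at C3 (same configuration as 15) | COc1cc(C[C@@]2(C=O)CO[C@H](c3ccc(OCc4ccccc4)c(OC)c3)[C@H]2CO[Si](c2ccccc2)(c2ccccc2)C(C)(C)C)ccc1OCc1ccccc1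
F5 | step 8 | 4-formyloxy oxolane with CH2OSi(t-Bu)Ph2 at C3 | COc1cc(C[C@@]2(OC=O)CO[C@H](c3ccc(OCc4ccccc4)c(OC)c3)[C@H]2CO[Si](c2ccccc2)(c2ccccc2)C(C)(C)C)ccc1OCc1ccccc1
F6 | step 8 | 4-hydroxy oxolane with CH2OSi(t-Bu)Ph2 at C3 | COc1cc(C[C@@]2(O)CO[C@H](c3ccc(OCc4ccccc4)c(OC)c3)[C@H]2CO[Si](c2ccccc2)(c2ccccc2)C(C)(C)C)ccc1OCc1ccccc1
F7 | step 8 | di-O-benzyl olivil (free primary and tertiary hydroxyl groups) | COc1cc(C[C@@]2(O)CO[C@H](c3ccc(OCc4ccccc4)c(OC)c3)[C@H]2CO)ccc1OCc1ccccc1
F8 | step 9 | oxolane-4-carboxylic acid derived from 15 | COc1cc(C[C@@]2(C(=O)O)CO[C@H](c3ccc(OCc4ccccc4)c(OC)c3)[C@H]2COC(C)=O)ccc1OCc1ccccc1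
F9 | step 9 | 2-thioxopyridin-1(2H)-yl ester of F8 | COc1cc(C[C@@]2(C(=O)ON3C=CC=CC3=S)CO[C@H](c3ccc(OCc4ccccc4)c(OC)c3)[C@H]2COC(C)=O)ccc1OCc1ccccc1
F10 | step 9 | 4-hydroperoxy oxolane | COc1cc(C[C@@]2(OO)CO[C@H](c3ccc(OCc4ccccc4)c(OC)c3)[C@H]2COC(C)=O)ccc1OCc1ccccc1
F11 | step 5 | pinacol alkenylboronate derived from 6 (boron cis to CH2OH) | OC/C=C(\B1OC(C)(C)C(C)(C)O1)[C@H]1COC(C)(C)O1
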